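**Plan**

1. Retrosynthesis: first the silyl groups and the aryl–C(=O) bond (Weinreb amide plus aryl Grignard reagent), then, in one cut, the O1–C7 ether bond and the C5=C6 olefin of the 2,3,4,7-tetrahydrooxepine, last the bond from quaternary C2 to its allyl-derived chain.
2. Enabling feature: ring atoms O1–C2–C3–C4–C5 are a γ-hydroxy aldehyde with the hydroxyl on tertiary C2, that is a five-membered lactol (oxolane). C6–C7, the only ring atoms that carry the side chain, are a 1-substituted vinyl unit, which a vinylphosphonium salt delivers as acceptor (C7) and latent ylide (C6).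
3. Forward: lactol 11 (five steps from (R)-malic acid) and vinylphosphonium salt 18 (four steps from 6-methylhept-5-en-2-one) are joined in step 10, which expands the oxolane lactol by two carbons to the oxepine. Ester hydrolysis, aryl ketone formation and global desilylation follow.
4. Stereochemistry: the only stereocentre, C2 (R), comes from (R)-malic acid and is made quaternary with retention by self-regeneration of stereocentres. The (E) side-chain olefin comes from SeO2 allylic oxidation, and the position of the ring olefin is fixed by the Wittig closure.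

Key step: step 10

Assumption: lactol 11 is carried on as its mixture of C5 epimers, since both open to the same hydroxy aldehyde under the basic conditions of step 10.

**Step 1**
Reactants: 1 (R)-malic acid; 2 pivalaldehyde
Product: 3 2-[(2R,4R)-2-tert-butyl-5-oxo-1,3-dioxolan-4-yl]acetic acid (cis)
Conditions: t-BuCHO (2 equiv), TsOH·H2O (cat.), H2SO4 (cat.), pentane, reflux, Dean–Stark; recrystallisation
Reagents that add atoms: none
Why: Acid-catalysed acetalisation of the α-hydroxy acid unit with water removal should give the cis-dioxolanone, the acetal centre being set under thermodynamic control by the untouched (R) centre and the minor trans isomer being removed by crystallisation.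

**Step 2**
Reactants: 3 2-[(2R,4R)-2-tert-butyl-5-oxo-1,3-dioxolan-4-yl]acetic acid; 4 allyl bromide
Product: 6 2-[(2R,4R)-2-tert-butyl-5-oxo-4-(prop-2-en-1-yl)-1,3-dioxolan-4-yl]acetic acid, via dilithium enolate 5 (not isolated)
Conditions: LiN(SiMe3)2 (2.1 equiv), THF, −78 °C; allyl bromide, −78 → −20 °C; 1 M HCl
Reagents that add atoms: none
Why: In this enolate alkylation by self-regeneration of stereocentres, the planar enolate 5 should be attacked on the face opposite the tert-butyl group, so allyl takes the place of the former hydrogen and the quaternary centre forms with net retention (R).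

**Step 3**
Reactants: 6 2-[(2R,4R)-2-tert-butyl-5-oxo-4-(prop-2-en-1-yl)-1,3-dioxolan-4-yl]acetic acid; 7 N,O-dimethylhydroxylamine hydrochloride
Product: 9 2-[(2R,4R)-2-tert-butyl-5-oxo-4-(prop-2-en-1-yl)-1,3-dioxolan-4-yl]-N-methoxy-N-methylacetamide, via acyl imidazolide 8 (not isolated)
Conditions: CDI (1.1 equiv), CH2Cl2, 0 °C → rt; MeNH(OMe)·HCl (1.3 equiv), rt
Reagents that add atoms: none
Why: Amide coupling through the acyl imidazolide should convert only the free side-chain acid into the Weinreb amide, because the hindered dioxolanone carbonyl is far less reactive towards the weakly nucleophilic amine.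

**Step 4**
Reactants: 9 2-[(2R,4R)-2-tert-butyl-5-oxo-4-(prop-2-en-1-yl)-1,3-dioxolan-4-yl]-N-methoxy-N-methylacetamide
Product: 10 methyl (2R)-2-hydroxy-2-{2-[methoxy(methyl)amino]-2-oxoethyl}pent-4-enoate
Conditions: NaOMe (0.2 equiv), MeOH, 0 °C
Reagents that add atoms: methanol, CO
Why: Methoxide-catalysed transesterification opens the dioxolanone at its lactone carbonyl and the hemiacetal alkoxide expels pivalaldehyde, which should unmask the tertiary alcohol as its methyl ester without touching the quaternary centre.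

**Step 5**
Reactants: 10 methyl (2R)-2-hydroxy-2-{2-[methoxy(methyl)amino]-2-oxoethyl}pent-4-enoate
Product: 11 methyl (2R)-5-hydroxy-2-{2-[methoxy(methyl)amino]-2-oxoethyl}oxolane-2-carboxylate (lactol, both C5 epimers)
Conditions: PdCl2(PhCN)2 (10 mol %), CuCl2·2H2O (10 mol %), AgNO2 (5 mol %), O2 (1 atm), t-BuOH/MeNO2 15:1, rt
Reagents that add atoms: dioxygen, O=O
Why: The nitrite-modified, aldehyde-selective (anti-Markovnikov) Wacker oxidation, reinforced by the homoallylic hydroxyl group, should oxidise the terminal olefin carbon to the aldehyde, which the tertiary alcohol traps at once as the five-membered lactol.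

**Step 6**
Reactants: 12 6-methylhept-5-en-2-one
Product: 13 (5E)-7-hydroxy-6-methylhept-5-en-2-one
Conditions: SeO2 (0.3 equiv), t-BuOOH (2.5 equiv), salicylic acid (0.1 equiv), CH2Cl2, rt
Reagents that add atoms: selenium dioxide, O=[Se]=O; tert-butyl hydroperoxide, CC(C)(C)OO
Why: Catalytic SeO2 allylic oxidation (Riley oxidation, ene reaction then [2,3]-sigmatropic shift) should hydroxylate the (E)-methyl group of the trisubstituted olefin, which fixes the (E) geometry of the side chain.

**Step 7**
Reactants: 13 (5E)-7-hydroxy-6-methylhept-5-en-2-one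
Product: 14 (5E)-7-[(tert-butyldimethylsilyl)oxy]-6-methylhept-5-en-2-one
Conditions: TBSCl (1.2 equiv), imidazole (2 equiv), DMF, 0 °C → rt
Reagents that add atoms: tert-butyldimethylsilyl chloride, CC(C)(C)[Si](C)(C)Cl
Why: Imidazole-promoted silylation of the primary allylic alcohol should give the silyl ether that shields this hydroxyl group from the bases of steps 8, 10 and 13.

**Step 8**
Reactants: 14 (5E)-7-[(tert-butyldimethylsilyl)oxy]-6-methylhept-5-en-2-one
Product: 16 (5E)-7-[(tert-butyldimethylsilyl)oxy]-6-methylhepta-1,5-dien-2-yl trifluoromethanesulfonate, via lithium enolate 15 (not isolated)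
Conditions: LiN(i-Pr)2 (1.1 equiv), THF, −78 °C; PhNTf2 (1.1 equiv), −78 → 0 °C; aq NH4Cl
Reagents that add atoms: N-phenylbis(trifluoromethanesulfonimide), O=S(=O)(N(c1ccccc1)S(=O)(=O)C(F)(F)F)C(F)(F)F
Why: Kinetic deprotonation at −78 °C takes place at the methyl group, and O-triflation of the terminal enolate should give the 2-triflyloxy-1-alkene (enol triflate formation).

**Step 9**
Reactants: 16 (5E)-7-[(tert-butyldimethylsilyl)oxy]-6-methylhepta-1,5-dien-2-yl trifluoromethanesulfonate; 17 triphenylphosphine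
Product: 18 [(5E)-7-[(tert-butyldimethylsilyl)oxy]-6-methylhepta-1,5-dien-2-yl]triphenylphosphonium trifluoromethanesulfonate
Conditions: PPh3 (1.05 equiv), Pd(PPh3)4 (3 mol %), THF, 65 °C
Reagents that add atoms: none
Why: Pd-catalysed C–P coupling of a vinyl triflate with PPh3 (oxidative addition to zerovalent palladium, then reductive elimination of the vinylphosphonium ion) should give the 1-substituted vinylphosphonium salt under neutral conditions that leave the silyl ether and the (E)-olefin alone.

**Step 10**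
Reactants: 11 methyl (2R)-5-hydroxy-2-{2-[methoxy(methyl)amino]-2-oxoethyl}oxolane-2-carboxylate; 18 [(5E)-7-[(tert-butyldimethylsilyl)oxy]-6-methylhepta-1,5-dien-2-yl]triphenylphosphonium trifluoromethanesulfonate
Product: 21 methyl (2R)-6-[(3E)-5-[(tert-butyldimethylsilyl)oxy]-4-methylpent-3-en-1-yl]-2-{2-[methoxy(methyl)amino]-2-oxoethyl}-2,3,4,7-tetrahydrooxepine-2-carboxylate, via sodium alkoxide aldehyde 19 (not isolated), via phosphonium ylide 20 (not isolated)
Conditions: NaH (1.1 equiv), THF, 0 °C; 18, THF, 0 → 60 °C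
Reagents that add atoms: none
Why: NaH deprotonates lactol 11, whose ring-opened form 19 is a tertiary alkoxide with a free aldehyde; the alkoxide adds to the unsubstituted CH2 terminus of 18 (oxa-Michael addition, forming O1–C7) and so creates the non-stabilised ylide 20 at C6, which closes on the C5 aldehyde by intramolecular Wittig olefination (forming C5=C6) with loss of Ph3P=O. The closest known reaction type is the Schweizer annulation of hydroxy carbonyl compounds with vinylphosphonium salts, applied here to a γ-lactol so that it amounts to a two-carbon ring expansion of the oxolane to the oxepine. The oxepine ring closes by 7-exo-trig attack of the C6 ylide carbon on the C5 aldehyde, followed by collapse of the bicyclic oxaphosphetane, so the olefin can only lie between C5 and C6 and can only be cis within the ring. No stereocentre is formed, and the quaternary C2 is preserved because it has no α-hydrogen and its β-carbonyl is an amide, which should suppress retro-aldol cleavage of alkoxide 19. The step needs the tertiary alkoxide, not the lactol oxygen, to end up on C7, and it needs addition to outrun base-induced isomerisation of 18; the reversibility of the oxa-Michael addition (β-alkoxy ylides eject alkoxide again) should funnel the adducts to the one ylide that has an aldehyde within reach, where the Wittig step is irreversible. The regiochemistry of the trisubstituted olefin is secured by phosphorus sitting on C6, the carbon that already carries the side chain.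

**Step 11**
Reactants: 21 methyl (2R)-6-[(3E)-5-[(tert-butyldimethylsilyl)oxy]-4-methylpent-3-en-1-yl]-2-{2-[methoxy(methyl)amino]-2-oxoethyl}-2,3,4,7-tetrahydrooxepine-2-carboxylate
Product: 22 (2R)-6-[(3E)-5-[(tert-butyldimethylsilyl)oxy]-4-methylpent-3-en-1-yl]-2-{2-[methoxy(methyl)amino]-2-oxoethyl}-2,3,4,7-tetrahydrooxepine-2-carboxylic acid
Conditions: LiOH·H2O (3 equiv), THF/MeOH/H2O 3:1:1, rt; 1 M HCl to pH 4, 0 °C
Reagents that add atoms: lithium hydroxide, [Li+].[OH-]
Why: Saponification of the α-alkoxy methyl ester should be faster than hydrolysis of the Weinreb amide, and it is placed before ketone formation because the later β-alkoxy ketone would be open to base-induced β-elimination.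

**Step 12**
Reactants: 23 2-bromobenzene-1,4-diol
Product: 24 2-bromo-1,4-bis[(tert-butyldimethylsilyl)oxy]benzene
Conditions: TBSCl (2.4 equiv), imidazole (5 equiv), DMF, rt
Reagents that add atoms: tert-butyldimethylsilyl chloride, CC(C)(C)[Si](C)(C)Cl
Why: Imidazole-promoted silylation of both phenols should give a bromide that forms a Grignard reagent and whose protecting groups leave together with the side-chain silyl ether in the last step.

**Step 13**
Reactants: 22 (2R)-6-[(3E)-5-[(tert-butyldimethylsilyl)oxy]-4-methylpent-3-en-1-yl]-2-{2-[methoxy(methyl)amino]-2-oxoethyl}-2,3,4,7-tetrahydrooxepine-2-carboxylic acid; 24 2-bromo-1,4-bis[(tert-butyldimethylsilyl)oxy]benzene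
Product: 27 (2R)-2-(2-{2,5-bis[(tert-butyldimethylsilyl)oxy]phenyl}-2-oxoethyl)-6-[(3E)-5-[(tert-butyldimethylsilyl)oxy]-4-methylpent-3-en-1-yl]-2,3,4,7-tetrahydrooxepine-2-carboxylic acid, via aryl Grignard reagent 25 (not isolated), via chloromagnesium carboxylate 26 (not isolated)
Conditions: 24, Mg, LiCl, THF, rt; 22, i-PrMgCl (1.0 equiv), THF, −40 °C; combine (25, 1.6 equiv), −40 → 0 °C; aq NH4Cl
Reagents that add atoms: none
Why: In this Weinreb ketone synthesis the acid is first masked as its magnesium salt, which is inert to Grignard reagents, and the aryl Grignard reagent should then add once to the Weinreb amide to give a stable magnesium chelate that releases the aryl ketone only on work-up.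

**Step 14**
Reactants: 27 (2R)-2-(2-{2,5-bis[(tert-butyldimethylsilyl)oxy]phenyl}-2-oxoethyl)-6-[(3E)-5-[(tert-butyldimethylsilyl)oxy]-4-methylpent-3-en-1-yl]-2,3,4,7-tetrahydrooxepine-2-carboxylic acid
Product: 28 (2R)-2-[2-(2,5-dihydroxyphenyl)-2-oxoethyl]-6-[(3E)-5-hydroxy-4-methylpent-3-en-1-yl]-2,3,4,7-tetrahydrooxepine-2-carboxylic acid
Conditions: HF·pyridine, pyridine, THF, 0 °C → rt
Reagents that add atoms: none
Why: Fluoride-mediated cleavage of the two aryl silyl ethers and the primary allylic silyl ether should proceed under mildly acidic conditions that avoid β-elimination at the β-alkoxy ketone and leave the olefins and the acid intact.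

**Compound list**

1 | (R)-malic acid, (2R)-2-hydroxybutanedioic acid | O[C@H](CC(=O)O)C(=O)O | starting material
2 | pivalaldehyde | CC(C)(C)C=O | starting material
3 | 2-[(2R,4R)-2-tert-butyl-5-oxo-1,3-dioxolan-4-yl]acetic acid | CC(C)(C)[C@@H]1O[C@H](CC(=O)O)C(=O)O1 | intermediate
4 | allyl bromide | C=CCBr | starting material
5 | dilithium enolate carboxylate of 3 | CC(C)(C)[C@@H]1OC(CC(=O)[O-])=C([O-])O1.[Li+].[Li+] | intermediate
6 | 2-[(2R,4R)-2-tert-butyl-5-oxo-4-(prop-2-en-1-yl)-1,3-dioxolan-4-yl]acetic acid | CC(C)(C)[C@@H]1O[C@](CC=C)(CC(=O)O)C(=O)O1 | intermediate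
7 | N,O-dimethylhydroxylamine hydrochloride | CNOC.Cl | starting material
8 | acyl imidazolide of 6 | CC(C)(C)[C@@H]1O[C@](CC=C)(CC(=O)n2ccnc2)C(=O)O1 | intermediate
9 | 2-[(2R,4R)-2-tert-butyl-5-oxo-4-(prop-2-en-1-yl)-1,3-dioxolan-4-yl]-N-methoxy-N-methylacetamide | CC(C)(C)[C@@H]1O[C@](CC=C)(CC(=O)N(C)OC)C(=O)O1 | intermediate
10 | methyl (2R)-2-hydroxy-2-{2-[methoxy(methyl)amino]-2-oxoethyl}pent-4-enoate | C=CC[C@@](O)(CC(=O)N(C)OC)C(=O)OC | intermediate
11 | methyl (2R)-5-hydroxy-2-{2-[methoxy(methyl)amino]-2-oxoethyl}oxolane-2-carboxylate (both C5 epimers) | COC(=O)[C@]1(CC(=O)N(C)OC)CCC(O)O1 | intermediate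
12 | 6-methylhept-5-en-2-one | CC(C)=CCCC(C)=O | starting material
13 | (5E)-7-hydroxy-6-methylhept-5-en-2-one | CC(=O)CC/C=C(\C)CO | intermediate
14 | (5E)-7-[(tert-butyldimethylsilyl)oxy]-6-methylhept-5-en-2-one | CC(=O)CC/C=C(\C)CO[Si](C)(C)C(C)(C)C | intermediate
15 | terminal lithium enolate of 14 | [Li+].[O-]C(=C)CC/C=C(\C)CO[Si](C)(C)C(C)(C)C | intermediate
16 | (5E)-7-[(tert-butyldimethylsilyl)oxy]-6-methylhepta-1,5-dien-2-yl trifluoromethanesulfonate | C=C(CC/C=C(\C)CO[Si](C)(C)C(C)(C)C)OS(=O)(=O)C(F)(F)F | intermediate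
17 | triphenylphosphine | c1ccc(cc1)P(c1ccccc1)c1ccccc1 | starting material
18 | [(5E)-7-[(tert-butyldimethylsilyl)oxy]-6-methylhepta-1,5-dien-2-yl]triphenylphosphonium trifluoromethanesulfonate | C=C(CC/C=C(\C)CO[Si](C)(C)C(C)(C)C)[P+](c1ccccc1)(c1ccccc1)c1ccccc1.[O-]S(=O)(=O)C(F)(F)F | intermediate
19 | sodium alkoxide of methyl (2R)-2-hydroxy-2-{2-[methoxy(methyl)amino]-2-oxoethyl}-5-oxopentanoate (ring-opened 11) | O=CCC[C@@]([O-])(CC(=O)N(C)OC)C(=O)OC.[Na+] | intermediate
20 | phosphonium ylide formed by oxa-Michael addition of 19 to 18 | O=CCC[C@@](CC(=O)N(C)OC)(C(=O)OC)OC[C-](CC/C=C(\C)CO[Si](C)(C)C(C)(C)C)[P+](c1ccccc1)(c1ccccc1)c1ccccc1 | intermediate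
21 | methyl (2R)-6-[(3E)-5-[(tert-butyldimethylsilyl)oxy]-4-methylpent-3-en-1-yl]-2-{2-[methoxy(methyl)amino]-2-oxoethyl}-2,3,4,7-tetrahydrooxepine-2-carboxylate | C/C(=C\CCC1=CCC[C@@](CC(=O)N(C)OC)(C(=O)OC)OC1)CO[Si](C)(C)C(C)(C)C | intermediate
22 | (2R)-6-[(3E)-5-[(tert-butyldimethylsilyl)oxy]-4-methylpent-3-en-1-yl]-2-{2-[methoxy(methyl)amino]-2-oxoethyl}-2,3,4,7-tetrahydrooxepine-2-carboxylic acid | C/C(=C\CCC1=CCC[C@@](CC(=O)N(C)OC)(C(=O)O)OC1)CO[Si](C)(C)C(C)(C)C | intermediate
23 | 2-bromobenzene-1,4-diol | Oc1ccc(O)c(Br)c1 | starting material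
24 | 2-bromo-1,4-bis[(tert-butyldimethylsilyl)oxy]benzene | CC(C)(C)[Si](C)(C)Oc1ccc(O[Si](C)(C)C(C)(C)C)c(Br)c1 | intermediate
25 | {2,5-bis[(tert-butyldimethylsilyl)oxy]phenyl}magnesium bromide | CC(C)(C)[Si](C)(C)Oc1ccc(O[Si](C)(C)C(C)(C)C)c([Mg]Br)c1 | intermediate
26 | chloromagnesium carboxylate of 22 | C/C(=C\CCC1=CCC[C@@](CC(=O)N(C)OC)(C(=O)O[Mg]Cl)OC1)CO[Si](C)(C)C(C)(C)C | intermediate
27 | (2R)-2-(2-{2,5-bis[(tert-butyldimethylsilyl)oxy]phenyl}-2-oxoethyl)-6-[(3E)-5-[(tert-butyldimethylsilyl)oxy]-4-methylpent-3-en-1-yl]-2,3,4,7-tetrahydrooxepine-2-carboxylic acid | C/C(=C\CCC1=CCC[C@@](CC(=O)c2cc(O[Si](C)(C)C(C)(C)C)ccc2O[Si](C)(C)C(C)(C)C)(C(=O)O)OC1)CO[Si](C)(C)C(C)(C)C | intermediate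
28 | (2R)-2-[2-(2,5-dihydroxyphenyl)-2-oxoethyl]-6-[(3E)-5-hydroxy-4-methylpent-3-en-1-yl]-2,3,4,7-tetrahydrooxepine-2-carboxylic acid | C/C(=C\CCC1=CCC[C@@](CC(=O)c2cc(O)ccc2O)(C(=O)O)OC1)CO | target

**Step count and risks**

Total: 14 steps. Longest linear sequence: 9 steps (steps 1–5, 10, 11, 13, 14).

Steps most likely to fail:

1. Step 10. The oxa-Michael equilibrium may rest on the adduct of the lactol oxygen, or the basic alkoxide may shift the double bond of the vinylphosphonium salt into the chain, so that the ylide never meets the aldehyde. The fallback builds the two bonds separately, setting out from 11 and 16 and coming back at 21. Methylenation of lactol 11 (Ph3P=CH2 from Ph3PCH3Br and KN(SiMe3)2, THF) would give methyl (2R)-2-hydroxy-2-{2-[methoxy(methyl)amino]-2-oxoethyl}hex-5-enoate F1. Stille coupling of triflate 16 with Bu3SnCH2OH (Pd(PPh3)4, LiCl, dioxane) would give (5E)-7-[(tert-butyldimethylsilyl)oxy]-6-methyl-2-methylidenehept-5-en-1-ol F2, and Appel bromination (CBr4, PPh3) would give tert-butyl{[(2E)-6-(bromomethyl)-2-methylhepta-2,6-dien-1-yl]oxy}dimethylsilane F3. O-Alkylation of F1 with F3 (NaH, Bu4NI, DMF, 0 °C) would give methyl (2R)-2-{[(5E)-7-[(tert-butyldimethylsilyl)oxy]-6-methyl-2-methylidenehept-5-en-1-yl]oxy}-2-{2-[methoxy(methyl)amino]-2-oxoethyl}hex-5-enoate F4. Ring-closing metathesis with the second-generation Hoveyda–Grubbs catalyst (C31H38Cl2N2ORu, CH2Cl2, 40 °C) would then close C5=C6 and give 21.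

2. Step 5. Oxygen may be delivered to the internal olefin carbon (methyl ketone formation), or the olefin may migrate before oxidation. The fallback fixes the regiochemistry by hydroboration, setting out from 9 and coming back at 11. Hydroboration of 9 with 9-BBN (THF, rt) and oxidation (NaBO3·4H2O, pH 7) would give 2-[(2R,4R)-2-tert-butyl-4-(3-hydroxypropyl)-5-oxo-1,3-dioxolan-4-yl]-N-methoxy-N-methylacetamide F5. Dess–Martin oxidation would give 2-[(2R,4R)-2-tert-butyl-5-oxo-4-(3-oxopropyl)-1,3-dioxolan-4-yl]-N-methoxy-N-methylacetamide F6. Methanolysis (NaOMe cat., MeOH, 0 °C) would open the dioxolanone, and the freed tertiary alcohol would close on the aldehyde to give lactol 11.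

3. Step 13. The magnesium carboxylate may aggregate and slow the addition, so that deprotonation next to the amide and β-elimination of the ring oxygen take over. The fallback keeps the acid as its methyl ester during the addition and frees it afterwards without base, setting out from 21 and coming back at 27. Addition of Grignard reagent 25 to 21 (THF, −40 → 0 °C), where the Weinreb amide should react before the hindered ester, would give methyl (2R)-2-(2-{2,5-bis[(tert-butyldimethylsilyl)oxy]phenyl}-2-oxoethyl)-6-[(3E)-5-[(tert-butyldimethylsilyl)oxy]-4-methylpent-3-en-1-yl]-2,3,4,7-tetrahydrooxepine-2-carboxylate F7. Neutral ester cleavage with Me3SnOH (1,2-dichloroethane, 70 °C) would then give 27.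

**Further compounds**

F1 | step 10 | methyl (2R)-2-hydroxy-2-{2-[methoxy(methyl)amino]-2-oxoethyl}hex-5-enoate | C=CCC[C@@](O)(CC(=O)N(C)OC)C(=O)OC
F2 | step 10 | (5E)-7-[(tert-butyldimethylsilyl)oxy]-6-methyl-2-methylidenehept-5-en-1-ol | C=C(CO)CC/C=C(\C)CO[Si](C)(C)C(C)(C)C
F3 | step 10 | tert-butyl{[(2E)-6-(bromomethyl)-2-methylhepta-2,6-dien-1-yl]oxy}dimethylsilane | C=C(CBr)CC/C=C(\C)CO[Si](C)(C)C(C)(C)C
F4 | step 10 | methyl (2R)-2-{[(5E)-7-[(tert-butyldimethylsilyl)oxy]-6-methyl-2-methylidenehept-5-en-1-yl]oxy}-2-{2-[methoxy(methyl)amino]-2-oxoethyl}hex-5-enoate | C=CCC[C@@](CC(=O)N(C)OC)(C(=O)OC)OCC(=C)CC/C=C(\C)CO[Si](C)(C)C(C)(C)C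
F5 | step 5 | 2-[(2R,4R)-2-tert-butyl-4-(3-hydroxypropyl)-5-oxo-1,3-dioxolan-4-yl]-N-methoxy-N-methylacetamide | CC(C)(C)[C@@H]1O[C@](CCCO)(CC(=O)N(C)OC)C(=O)O1
F6 | step 5 | 2-[(2R,4R)-2-tert-butyl-5-oxo-4-(3-oxopropyl)-1,3-dioxolan-4-yl]-N-methoxy-N-methylacetamide | CC(C)(C)[C@@H]1O[C@](CCC=O)(CC(=O)N(C)OC)C(=O)O1
F7 | step 13 | methyl (2R)-2-(2-{2,5-bis[(tert-butyldimethylsilyl)oxy]phenyl}-2-oxoethyl)-6-[(3E)-5-[(tert-butyldimethylsilyl)oxy]-4-methylpent-3-en-1-yl]-2,3,4,7-tetrahydrooxepine-2-carboxylate | C/C(=C\CCC1=CCC[C@@](CC(=O)c2cc(O[Si](C)(C)C(C)(C)C)ccc2O[Si](C)(C)C(C)(C)C)(C(=O)OC)OC1)CO[Si](C)(C)C(C)(C)C
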